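## Retrosynthetic overview

1. The target is disconnected at O–C3: the C5 hydroperoxide opens a β-lactone at its quaternary C–O carbon (5-exo, inversion), which closes the 1,2-dioxolane and releases the CH2CO2H arm in the same step.
2. The β-lactone comes from a tertiary β-hydroxy acid, made by catalytic asymmetric allylboration of a β-peroxy methyl ketone and cleavage of the allyl C=C.
3. The C5 tertiary hydroperoxide comes from H2O2 opening (inversion) of a 2,2,4-trisubstituted oxetane, itself from asymmetric allylboration of methyl ketone 8 and Markovnikov hydration.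
4. Ketone 8 comes from (R)-citronellal by Wittig olefination, Cu-catalysed asymmetric methyl conjugate addition (anti-1,3-dimethyl), cross-metathesis and hydrogenation (Ph(CH2)8 chain).
5. Ring order: oxetane (temporary, step 7), then β-lactone (temporary, step 13), then the 1,2-dioxolane (step 14, the only ring of the target).

Assumption: (R)-citronellal of at least 97% ee is used, and in the catalyst-controlled steps 2, 5 and 11 the ligand enantiomer written is the one taken to deliver the face drawn; if a sense proves opposite, the mirror-image ligand is used with nothing else changed.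

## Route

Step 1
Reactants: 1 (R)-citronellal; 2 1-(triphenyl-λ5-phosphanylidene)propan-2-one
Product: 3 (3E,6R)-6,10-dimethylundeca-3,9-dien-2-one
Conditions: 2 (1.2 equiv), CH2Cl2, 40 °C, 16 h
Reagents that add atoms: 1-(triphenyl-λ5-phosphanylidene)propan-2-one, CC(=O)C=P(c1ccccc1)(c1ccccc1)c1ccccc1
Why: Wittig olefination with a stabilised ylide gives the E-enone; the citronellal stereocentre is β to the aldehyde, is not touched and becomes C6 (the later C4' methyl centre, R).

Step 2
Reactants: 3 (3E,6R)-6,10-dimethylundeca-3,9-dien-2-one; 4 methylmagnesium bromide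
Product: 5 (4S,6R)-4,6,10-trimethylundec-9-en-2-one
Conditions: MeMgBr (1.3 equiv), CuBr·SMe2 (5 mol %), (S)-1-[(R)-2-(diphenylphosphino)ferrocenyl]ethyldicyclohexylphosphine (6 mol %), t-BuOMe, −78 °C; NH4Cl (aq)
Reagents that add atoms: methylmagnesium bromide, C[Mg]Br
Why: Copper-catalysed asymmetric conjugate addition of a Grignard reagent to an acyclic enone; the chiral ferrocenyl diphosphine directs methyl to one enone face and sets C4 (S), anti to the C6 methyl, under catalyst control.

Step 3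
Reactants: 5 (4S,6R)-4,6,10-trimethylundec-9-en-2-one; 6 6-phenylhex-1-ene
Product: 7 (4S,6R,9E)-4,6-dimethyl-14-phenyltetradec-9-en-2-one (9Z isomer also present)
Conditions: 6 (3 equiv), second-generation Hoveyda–Grubbs catalyst (5 mol %), CH2Cl2, 40 °C, argon sweep
Reagents that add atoms: 6-phenylhex-1-ene, C=CCCCCc1ccccc1
Why: Olefin cross-metathesis exchanges the isopropylidene terminus for the phenylpentyl-substituted alkylidene with loss of volatile isobutene; no stereocentre is involved and the E/Z ratio is irrelevant.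

Step 4
Reactants: 7 (4S,6R,9E)-4,6-dimethyl-14-phenyltetradec-9-en-2-one
Product: 8 (4S,6R)-4,6-dimethyl-14-phenyltetradecan-2-one
Conditions: H2 (1 atm), 10% Pd/C, EtOAc, rt
Reagents that add atoms: none
Why: Heterogeneous catalytic hydrogenation saturates the disubstituted alkene and leaves ketone, arene and both methyl stereocentres unchanged.

Step 5
Reactants: 8 (4S,6R)-4,6-dimethyl-14-phenyltetradecan-2-one; 9 2-allyl-1,3,2-dioxaborinane
Product: 10 (4R,6S,8R)-4,6,8-trimethyl-16-phenylhexadec-1-en-4-ol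
Conditions: 9 (1.5 equiv), (R)-3,3'-dibromo-1,1'-bi-2-naphthol (5 mol %), t-BuOH (2 equiv), toluene, rt, 48 h; H2O work-up
Reagents that add atoms: 2-allyl-1,3,2-dioxaborinane, C=CCB1OCCCO1
Why: Chiral-diol-catalysed asymmetric allylboration of a methyl ketone through a closed chair transition state that distinguishes CH3 from CH2R; this sets the tertiary carbinol (4R), which is the future C5 before its planned inversion.

Step 6
Reactants: 10 (4R,6S,8R)-4,6,8-trimethyl-16-phenylhexadec-1-en-4-ol; 11 dioxygen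
Product: 12 (2RS,4S,6S,8R)-4,6,8-trimethyl-16-phenylhexadecane-2,4-diol (C2 epimers)
Conditions: Co(acac)2 (20 mol %), PhSiH3 (2 equiv), O2 (1 atm), THF, rt
Reagents that add atoms: dioxygen, O=O
Why: Mukaiyama hydration (cobalt hydride H-atom transfer, O2 capture, reduction) gives the Markovnikov secondary alcohol; the new C2 centre forms unselectively on purpose, since it only carries the leaving group of step 7 and is erased in step 10.

Step 7
Reactants: 12 (2RS,4S,6S,8R)-4,6,8-trimethyl-16-phenylhexadecane-2,4-diol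
Product: 14 (2S,4RS)-2,4-dimethyl-2-[(2S,4R)-2,4-dimethyl-12-phenyldodecyl]oxetane, via secondary monotosylate 13 (not isolated)
Conditions: n-BuLi (1.0 equiv), THF, 0 °C; TsCl (1.0 equiv), 0 °C, 1 h; n-BuLi (1.05 equiv), 0 → 60 °C
Reagents that add atoms: none
Why: One-pot selective sulfonylation of the less hindered secondary hydroxyl followed by intramolecular Williamson etherification (4-exo-tet); the tertiary C–O bond is never broken, so the quaternary carbon keeps its configuration (2S in the oxetane).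

Step 8
Reactants: 14 (2S,4RS)-2,4-dimethyl-2-[(2S,4R)-2,4-dimethyl-12-phenyldodecyl]oxetane; 15 hydrogen peroxide
Product: 16 (2RS,4R,6S,8R)-4-hydroperoxy-4,6,8-trimethyl-16-phenylhexadecan-2-ol
Conditions: anhydrous H2O2 in Et2O (10 equiv), TMSOTf (20 mol %), Et2O, −78 → 0 °C
Reagents that add atoms: hydrogen peroxide, OO
Why: Lewis-acid-promoted perhydrolysis of an oxetane, which opens at the tertiary carbon in an SN2-like manner with inversion; both C4 epimers of the oxetane converge on the same (4R) tertiary hydroperoxide, the C5 centre of the target.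

Step 9
Reactants: 16 (2RS,4R,6S,8R)-4-hydroperoxy-4,6,8-trimethyl-16-phenylhexadecan-2-ol; 17 2-methoxypropene
Product: 18 (2RS,4R,6S,8R)-4-[(2-methoxypropan-2-yl)peroxy]-4,6,8-trimethyl-16-phenylhexadecan-2-ol
Conditions: 2-methoxypropene (1.5 equiv), PPTS (5 mol %), CH2Cl2, 0 °C
Reagents that add atoms: 2-methoxypropene, COC(C)=C
Why: Acid-catalysed peroxyketal formation; the hydroperoxide (α-effect nucleophile) adds to the oxocarbenium ion much faster than the secondary alcohol, so OOH is masked selectively and no stereocentre is touched.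

Step 10
Reactants: 18 (2RS,4R,6S,8R)-4-[(2-methoxypropan-2-yl)peroxy]-4,6,8-trimethyl-16-phenylhexadecan-2-ol
Product: 19 (4R,6S,8R)-4-[(2-methoxypropan-2-yl)peroxy]-4,6,8-trimethyl-16-phenylhexadecan-2-one
Conditions: Dess–Martin periodinane (1.5 equiv), NaHCO3, CH2Cl2, 0 °C → rt
Reagents that add atoms: none
Why: Dess–Martin oxidation of the secondary alcohol under buffered, non-basic conditions that spare the dialkyl peroxyketal; the epimeric C2 centre disappears, so a single compound results.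

Step 11
Reactants: 19 (4R,6S,8R)-4-[(2-methoxypropan-2-yl)peroxy]-4,6,8-trimethyl-16-phenylhexadecan-2-one; 9 2-allyl-1,3,2-dioxaborinane
Product: 20 (4R,6R,8S,10R)-6-[(2-methoxypropan-2-yl)peroxy]-4,6,8,10-tetramethyl-18-phenyloctadec-1-en-4-ol
Conditions: 9 (2 equiv), (R)-3,3'-dibromo-1,1'-bi-2-naphthol (10 mol %), t-BuOH (2 equiv), toluene, rt, 72 h; H2O work-up
Reagents that add atoms: 2-allyl-1,3,2-dioxaborinane, C=CCB1OCCCO1
Why: The same chiral-diol-catalysed asymmetric allylboration, now differentiating CH3 from a neopentyl-like CH2; the catalyst, not the remote quaternary peroxy carbon, sets the tertiary carbinol (4R), the future C3 before inversion.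

Step 12
Reactants: 20 (4R,6R,8S,10R)-6-[(2-methoxypropan-2-yl)peroxy]-4,6,8,10-tetramethyl-18-phenyloctadec-1-en-4-ol; 21 sodium periodate; 22 water
Product: 23 (3S,5R,7S,9R)-3-hydroxy-5-[(2-methoxypropan-2-yl)peroxy]-3,5,7,9-tetramethyl-17-phenylheptadecanoic acid
Conditions: KMnO4 (10 mol %), NaIO4 (5 equiv), t-BuOH/aq. phosphate buffer (pH 8), rt; citrate buffer (pH 5), 0 °C, extraction
Reagents that add atoms: sodium periodate, [Na+].[O-]I(=O)(=O)=O; water, O
Why: Lemieux–von Rudloff oxidative cleavage turns the terminal vinyl group into the carboxylic acid under mildly basic conditions that the acid-labile peroxyketal tolerates; no stereocentre is touched (the descriptor changes to 3S only through priorities).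

Step 13
Reactants: 23 (3S,5R,7S,9R)-3-hydroxy-5-[(2-methoxypropan-2-yl)peroxy]-3,5,7,9-tetramethyl-17-phenylheptadecanoic acid
Product: 24 (4S)-4-methyl-4-{(2R,4S,6R)-2-[(2-methoxypropan-2-yl)peroxy]-2,4,6-trimethyl-14-phenyltetradecyl}oxetan-2-one
Conditions: PhSO2Cl (2 equiv), pyridine, 0 °C, 16 h
Reagents that add atoms: none
Why: β-Lactonisation by carboxyl activation (mixed sulfonic anhydride) and attack of the tertiary hydroxyl on the acyl carbon; the carbinol C–O bond is retained, so the quaternary centre keeps its configuration.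

Step 14
Reactants: 24 (4S)-4-methyl-4-{(2R,4S,6R)-2-[(2-methoxypropan-2-yl)peroxy]-2,4,6-trimethyl-14-phenyltetradecyl}oxetan-2-one
Product: 26 2-[(3R,5R)-5-[(2S,4R)-2,4-dimethyl-12-phenyldodecyl]-3,5-dimethyl-1,2-dioxolan-3-yl]acetic acid, via free hydroperoxy β-lactone 25 (not isolated)
Conditions: AcOH/THF/H2O (4:2:1), 0 °C → rt; concentrate with toluene; then Sc(OTf)3 (10 mol %), CH2Cl2, −40 → 0 °C
Reagents that add atoms: none
Why: Proposed new method: after mild hydrolysis of the peroxyketal, Lewis-acid coordination to the lactone carbonyl weakens the tertiary alkyl C–O bond and the distal hydroperoxide oxygen attacks that carbon from the rear in a 5-exo-tet, SN2-like (tight ion pair) opening, so C3 is formed with inversion (3R, methyls cis) and the carboxylate leaving group becomes the CH2CO2H arm; the closest known reactions are the Lewis-acid-promoted 5-exo opening of oxetanes by pendant hydroperoxides and the alkyl C–O cleavage of β-lactones by internal oxygen nucleophiles with inversion.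

## Compound list

1 | (R)-citronellal, (3R)-3,7-dimethyloct-6-enal | C[C@H](CCC=C(C)C)CC=O | starting material
2 | 1-(triphenyl-λ5-phosphanylidene)propan-2-one | CC(=O)C=P(c1ccccc1)(c1ccccc1)c1ccccc1 | starting material
3 | (3E,6R)-6,10-dimethylundeca-3,9-dien-2-one | C[C@H](CCC=C(C)C)C/C=C/C(C)=O | intermediate
4 | methylmagnesium bromide | C[Mg]Br | starting material
5 | (4S,6R)-4,6,10-trimethylundec-9-en-2-one | C[C@H](CCC=C(C)C)C[C@H](C)CC(C)=O | intermediate
6 | 6-phenylhex-1-ene | C=CCCCCc1ccccc1 | starting material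
7 | (4S,6R,9E)-4,6-dimethyl-14-phenyltetradec-9-en-2-one (9E shown, 9Z also present) | C[C@H](CC/C=C/CCCCc1ccccc1)C[C@H](C)CC(C)=O | intermediate
8 | (4S,6R)-4,6-dimethyl-14-phenyltetradecan-2-one | C[C@H](CCCCCCCCc1ccccc1)C[C@H](C)CC(C)=O | intermediate
9 | 2-allyl-1,3,2-dioxaborinane | C=CCB1OCCCO1 | starting material
10 | (4R,6S,8R)-4,6,8-trimethyl-16-phenylhexadec-1-en-4-ol | C[C@H](CCCCCCCCc1ccccc1)C[C@H](C)C[C@@](O)(C)CC=C | intermediate
11 | dioxygen | O=O | starting material
12 | (2RS,4S,6S,8R)-4,6,8-trimethyl-16-phenylhexadecane-2,4-diol (C2 epimers) | C[C@H](CCCCCCCCc1ccccc1)C[C@H](C)C[C@@](O)(C)CC(C)O | intermediate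
13 | (2RS,4S,6S,8R)-4-hydroxy-4,6,8-trimethyl-16-phenylhexadecan-2-yl 4-methylbenzenesulfonate | C[C@H](CCCCCCCCc1ccccc1)C[C@H](C)C[C@@](O)(C)CC(C)OS(=O)(=O)c1ccc(C)cc1 | intermediate (not isolated)
14 | (2S,4RS)-2,4-dimethyl-2-[(2S,4R)-2,4-dimethyl-12-phenyldodecyl]oxetane (C4 epimers) | C[C@H](CCCCCCCCc1ccccc1)C[C@H](C)C[C@@]1(C)CC(C)O1 | intermediate
15 | hydrogen peroxide | OO | starting material
16 | (2RS,4R,6S,8R)-4-hydroperoxy-4,6,8-trimethyl-16-phenylhexadecan-2-ol (C2 epimers) | C[C@H](CCCCCCCCc1ccccc1)C[C@H](C)C[C@](OO)(C)CC(C)O | intermediate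
17 | 2-methoxypropene | COC(C)=C | starting material
18 | (2RS,4R,6S,8R)-4-[(2-methoxypropan-2-yl)peroxy]-4,6,8-trimethyl-16-phenylhexadecan-2-ol (C2 epimers) | C[C@H](CCCCCCCCc1ccccc1)C[C@H](C)C[C@](OOC(C)(C)OC)(C)CC(C)O | intermediate
19 | (4R,6S,8R)-4-[(2-methoxypropan-2-yl)peroxy]-4,6,8-trimethyl-16-phenylhexadecan-2-one | C[C@H](CCCCCCCCc1ccccc1)C[C@H](C)C[C@](OOC(C)(C)OC)(C)CC(C)=O | intermediate
20 | (4R,6R,8S,10R)-6-[(2-methoxypropan-2-yl)peroxy]-4,6,8,10-tetramethyl-18-phenyloctadec-1-en-4-ol | C[C@H](CCCCCCCCc1ccccc1)C[C@H](C)C[C@](OOC(C)(C)OC)(C)C[C@@](C)(CC=C)O | intermediate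
21 | sodium periodate | [Na+].[O-]I(=O)(=O)=O | starting material
22 | water | O | starting material
23 | (3S,5R,7S,9R)-3-hydroxy-5-[(2-methoxypropan-2-yl)peroxy]-3,5,7,9-tetramethyl-17-phenylheptadecanoic acid | C[C@H](CCCCCCCCc1ccccc1)C[C@H](C)C[C@](OOC(C)(C)OC)(C)C[C@@](C)(CC(=O)O)O | intermediate
24 | (4S)-4-methyl-4-{(2R,4S,6R)-2-[(2-methoxypropan-2-yl)peroxy]-2,4,6-trimethyl-14-phenyltetradecyl}oxetan-2-one | C[C@H](CCCCCCCCc1ccccc1)C[C@H](C)C[C@](OOC(C)(C)OC)(C)C[C@@]1(C)CC(=O)O1 | intermediate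
25 | (4S)-4-[(2R,4S,6R)-2-hydroperoxy-2,4,6-trimethyl-14-phenyltetradecyl]-4-methyloxetan-2-one | C[C@H](CCCCCCCCc1ccccc1)C[C@H](C)C[C@](OO)(C)C[C@@]1(C)CC(=O)O1 | intermediate (not isolated)
26 | 2-[(3R,5R)-5-[(2S,4R)-2,4-dimethyl-12-phenyldodecyl]-3,5-dimethyl-1,2-dioxolan-3-yl]acetic acid | C[C@H](CCCCCCCCc1ccccc1)C[C@H](C)C[C@]1(C)C[C@](C)(CC(=O)O)OO1 | target

## Step count and risk

Total step count: 14. Longest linear sequence: 14 steps, from (R)-citronellal 1 to 26.

The three steps most likely to fail: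

**Step 14 (β-lactone opening by the hydroperoxide; new chemistry).** The lactone may ionise without capture, giving decarboxylation, elimination or loss of stereochemical fidelity at C3. The fallback sets out from 20 and comes back at 26, and runs the same stereospecific closure on an oxetane, which ionises less readily. Ozonolysis of 20 (O3, CH2Cl2/MeOH, −78 °C, then NaBH4) gives (3R,5R,7S,9R)-5-[(2-methoxypropan-2-yl)peroxy]-3,5,7,9-tetramethyl-17-phenylheptadecane-1,3-diol F1. One-pot n-BuLi, TsCl, then n-BuLi (THF, 0 → 60 °C) converts it, by way of (3R,5R,7S,9R)-3-hydroxy-5-[(2-methoxypropan-2-yl)peroxy]-3,5,7,9-tetramethyl-17-phenylheptadecyl 4-methylbenzenesulfonate F2, into (2R)-2-{(2R,4S,6R)-2-[(2-methoxypropan-2-yl)peroxy]-2,4,6-trimethyl-14-phenyltetradecyl}-2-methyloxetane F3, with retention because the carbinol C–O bond is not broken. AcOH/THF/H2O frees (2R)-2-[(2R,4S,6R)-2-hydroperoxy-2,4,6-trimethyl-14-phenyltetradecyl]-2-methyloxetane F4. TMSOTf (10 mol %, CH2Cl2, −78 °C) then brings about the known 5-exo hydroperoxide–oxetane cyclisation with inversion to 2-[(3S,5R)-5-[(2S,4R)-2,4-dimethyl-12-phenyldodecyl]-3,5-dimethyl-1,2-dioxolan-3-yl]ethan-1-ol F5. Dess–Martin oxidation gives 2-[(3R,5R)-5-[(2S,4R)-2,4-dimethyl-12-phenyldodecyl]-3,5-dimethyl-1,2-dioxolan-3-yl]acetaldehyde F6, and NaClO2/NaH2PO4/2-methyl-2-butene returns to 26.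

**Step 8 (oxetane perhydrolysis).** Yields of such openings are moderate, and elimination or partial loss of inversion would erode C5. The fallback sets out from 8 and comes back at 16; it replaces the ionic opening by a radical peroxidation and gives up stereocontrol at the peroxy carbon. Ketone 8 is deprotonated at the methyl group (LiN(iPr)2, THF, −78 °C) and treated with acetaldehyde to give (2RS,6S,8R)-2-hydroxy-6,8-dimethyl-16-phenylhexadecan-4-one F7. Ph3P=CH2 (2.5 equiv, THF) gives (2RS,6S,8R)-6,8-dimethyl-4-methylidene-16-phenylhexadecan-2-ol F8. Hydroperoxysilylation with Co(acac)2, O2 and Et3SiH (EtOH, rt) gives (2RS,4RS,6S,8R)-4,6,8-trimethyl-16-phenyl-4-[(triethylsilyl)peroxy]hexadecan-2-ol F9 as a roughly 1:1 mixture at the peroxy carbon. Bu4NF/AcOH releases the hydroperoxide, that is 16 together with its 4S epimer. The route is rejoined at 16, and the unwanted epimer is removed by chromatography after step 10, at ketone 19, where only that centre differs.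

**Step 11 (asymmetric allylboration of the β-peroxy ketone).** The Lewis-acidic boron species may attack the peroxyketal, or the selectivity may be too low. The fallback sets out from 19 and comes back at 26; it replaces the allylation/lactone sequence (steps 11 to 14) by a peroxycarbenium alkylation. TsOH (cat.) in MeOH removes the ketal from 19; the liberated (4R,6S,8R)-4-hydroperoxy-4,6,8-trimethyl-16-phenylhexadecan-2-one F10 closes and is trapped as (3RS,5R)-5-[(2S,4R)-2,4-dimethyl-12-phenyldodecyl]-3-methoxy-3,5-dimethyl-1,2-dioxolane F11. TiCl4 (CH2Cl2, −78 °C) with tert-butyl[(1-methoxyethenyl)oxy]dimethylsilane adds the acetate unit to the dioxolanyl cation and gives methyl 2-[(3R,5R)-5-[(2S,4R)-2,4-dimethyl-12-phenyldodecyl]-3,5-dimethyl-1,2-dioxolan-3-yl]acetate F12 together with its C3 epimer. Facial bias is small, so the epimers are separated by HPLC. LiOH (THF/H2O) returns to 26.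

## Further compounds

F1 | step 14 | (3R,5R,7S,9R)-5-[(2-methoxypropan-2-yl)peroxy]-3,5,7,9-tetramethyl-17-phenylheptadecane-1,3-diol | C[C@H](CCCCCCCCc1ccccc1)C[C@H](C)C[C@](OOC(C)(C)OC)(C)C[C@@](C)(CCO)O
F2 | step 14 | (3R,5R,7S,9R)-3-hydroxy-5-[(2-methoxypropan-2-yl)peroxy]-3,5,7,9-tetramethyl-17-phenylheptadecyl 4-methylbenzenesulfonate | C[C@H](CCCCCCCCc1ccccc1)C[C@H](C)C[C@](OOC(C)(C)OC)(C)C[C@@](C)(CCOS(=O)(=O)c1ccc(C)cc1)O
F3 | step 14 | (2R)-2-{(2R,4S,6R)-2-[(2-methoxypropan-2-yl)peroxy]-2,4,6-trimethyl-14-phenyltetradecyl}-2-methyloxetane | C[C@H](CCCCCCCCc1ccccc1)C[C@H](C)C[C@](OOC(C)(C)OC)(C)C[C@@]1(C)CCO1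
F4 | step 14 | (2R)-2-[(2R,4S,6R)-2-hydroperoxy-2,4,6-trimethyl-14-phenyltetradecyl]-2-methyloxetane | C[C@H](CCCCCCCCc1ccccc1)C[C@H](C)C[C@](OO)(C)C[C@@]1(C)CCO1
F5 | step 14 | 2-[(3S,5R)-5-[(2S,4R)-2,4-dimethyl-12-phenyldodecyl]-3,5-dimethyl-1,2-dioxolan-3-yl]ethan-1-ol | C[C@H](CCCCCCCCc1ccccc1)C[C@H](C)C[C@]1(C)C[C@](C)(CCO)OO1
F6 | step 14 | 2-[(3R,5R)-5-[(2S,4R)-2,4-dimethyl-12-phenyldodecyl]-3,5-dimethyl-1,2-dioxolan-3-yl]acetaldehyde | C[C@H](CCCCCCCCc1ccccc1)C[C@H](C)C[C@]1(C)C[C@](C)(CC=O)OO1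
F7 | step 8 | (2RS,6S,8R)-2-hydroxy-6,8-dimethyl-16-phenylhexadecan-4-one | C[C@H](CCCCCCCCc1ccccc1)C[C@H](C)CC(=O)CC(C)O
F8 | step 8 | (2RS,6S,8R)-6,8-dimethyl-4-methylidene-16-phenylhexadecan-2-ol | C[C@H](CCCCCCCCc1ccccc1)C[C@H](C)CC(=C)CC(C)O
F9 | step 8 | (2RS,4RS,6S,8R)-4,6,8-trimethyl-16-phenyl-4-[(triethylsilyl)peroxy]hexadecan-2-ol | C[C@H](CCCCCCCCc1ccccc1)C[C@H](C)CC(C)(OO[Si](CC)(CC)CC)CC(C)O
F10 | step 11 | (4R,6S,8R)-4-hydroperoxy-4,6,8-trimethyl-16-phenylhexadecan-2-one | C[C@H](CCCCCCCCc1ccccc1)C[C@H](C)C[C@](OO)(C)CC(C)=O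
F11 | step 11 | (3RS,5R)-5-[(2S,4R)-2,4-dimethyl-12-phenyldodecyl]-3-methoxy-3,5-dimethyl-1,2-dioxolane | C[C@H](CCCCCCCCc1ccccc1)C[C@H](C)C[C@]1(C)CC(C)(OC)OO1
F12 | step 11 | methyl 2-[(3R,5R)-5-[(2S,4R)-2,4-dimethyl-12-phenyldodecyl]-3,5-dimethyl-1,2-dioxolan-3-yl]acetate | C[C@H](CCCCCCCCc1ccccc1)C[C@H](C)C[C@]1(C)C[C@](C)(CC(=O)OC)OO1
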